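**Compound numbers used throughout**
1 hexadecanedioic acid mono-tert-butyl ester · 2 tert-butyl 16-hydroxyhexadecanoate · 3 tert-butyl 16-oxohexadecanoate · 4 itaconic anhydride · 5 aldol-adduct hydroxy anhydride (not isolated) · 6 remote tert-butyl ester of the target · 7 target

## Analysis of the target

The target is a monocyclic oxolan-2-one, numbered here O1, C2 (bears the (CH2)14CO2H chain), C3 (bears CO2H), C4 (bears the exocyclic =CH2) and C5 (lactone C=O); the chain in the SMILES is read as fourteen CH2 groups ending in a carboxyl group. There are two adjacent stereocentres, C2 (R) and C3 (S), with the chain and the C3 carboxyl trans on the ring, which is also the thermodynamically preferred arrangement. The sensitive part is the C3(H)–C4(=CH2)–C5(=O) array: the methylidene is a Michael acceptor, and base can remove H3 (alpha to the carboxyl and allylic to the methylidene) to give a delocalised anion that reprotonates at the exocyclic carbon, which moves the double bond into the ring (C3=C4) and erases the C3 stereocentre. Two carboxyl groups must end up free while a third is tied up as the lactone, so the three carboxyl carbons must be told apart without a late basic hydrolysis. The remote carboxyl exerts no stereocontrol and is a matter of supply: C2, the fourteen CH2 groups and the carboxyl carbon are the sixteen carbons of a 16-oxohexadecanoic acid. The feature that invites the chosen strategy is that lactone carbon C5, ring carbon C4 with its exocyclic CH2, ring carbon C3 and the carboxyl carbon on C3 are, atom for atom, itaconic acid, with one carboxyl (C5) acylating O1 and the other free. The difficulty is therefore to make the C2–C3 bond with absolute and trans control while the methylidene is already in place, because every route that adds the methylidene afterwards pays with harsh steps on the finished core.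

## Retrosynthetic reasoning

**7 ⇒ 6.** Only the O–C(CH3)3 bond of the remote ester is cut. A tert-butyl ester is chosen because it is inert to the weakly basic key step and is removed by acidolysis, the one condition the methylidene lactone tolerates well. The forward reaction must free the acid without touching H3 or the exocyclic alkene.

**6 ⇒ 3 + 4 (through 5).** The C2–C3 bond and the O1–C5 acyl bond are cut together. This returns aldehyde 3 (C2 and the chain, sixteen carbons) and anhydride 4, which already holds C3, C4, the exocyclic CH2, C5 and the C3 carboxyl carbon at the right oxidation levels. The cut is made here because it is the only one that leaves the methylidene and the free C3 acid untouched in the precursor, so nothing has to be installed or unmasked on the ring afterwards. Forward, an amine–squaramide organocatalyst must enolise 4 at its ring CH2 and add that carbon to one face of 3, giving aldolate 5. The alkoxide of 5 then attacks the far anhydride carbonyl, so the anhydride ring is transposed into the lactone ring and the near carbonyl is released as the C3 carboxylic acid. The step is an addition followed by an isomerisation, so 6 holds every atom of 3 and 4. One operation thus forms one C–C bond, one C–O bond, the ring and both stereocentres from two achiral partners.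

**3 ⇒ 2 ⇒ 1.** Functional group changes only: aldehyde 3 comes from alcohol 2 by oxidation, and 2 from the commercial half ester 1 by chemoselective reduction of its free acid. Two routine steps are all the key step's precursor costs.

## Alternatives that were turned down

Alternative 1: the textbook route, aldol first and methylidene last. Disconnection: the exocyclic C4=CH2 bond is made at the end; the C2–C3 bond comes from an auxiliary-controlled syn-aldol between aldehyde 3 and a succinic half ester carried on a chiral oxazolidinone. Lactonisation, auxiliary cleavage and ester removal would give the saturated trans diacid A1, which is then carboxylated at C4 and methylenated by decarboxylative Mannich reaction. Turned down because the aldol sets the two stereocentres reliably but builds none of the delicate functionality. The methylidene must then be forced onto C4 at about 130 °C with a large excess of a magnesium carbonate reagent on the most advanced intermediate. With stoichiometric auxiliary and boron it needs six to seven steps from 3 for what the chosen key step does in one. It is kept as the fallback.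

Alternative 2: 2-(alkoxycarbonyl)allyl metal addition (Dreiding–Schmidt type). Disconnection: the same C2–C3 and O1–C5 bonds, with the nucleophile an allyl zinc, indium or boron species made from bromide A2; addition to 3 and lactonisation would give ester A3. Turned down on three structural grounds. In A2 the gamma ester is cis to the CH2–metal carbon, so a closed transition state leads to the syn adduct and hence the cis lactone, and the allylmetal equilibrates, giving mixtures. There is no dependable catalytic enantioselective version for this doubly acceptor-substituted reagent, so stoichiometric chiral boron and the less stable alkene geometry would be needed. Finally, the C3 methyl ester of A3 must be hydrolysed next to a lactone and a Michael acceptor, exactly the basic conditions that trigger loss of H3 and alkene migration.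

Alternative 3: dearomatisation and cyclopropane strain release. Disconnection: the C2–chain bond and the lactone C–O bond, with the ring carbons drawn from a cyclopropanated furan. Forward: asymmetric cyclopropanation of a furan-2-carboxylic ester (Cu(OTf)2 with a chiral bis(oxazoline) ligand) gives bicycle A4. Ozonolysis, allyl addition to the resulting cyclopropanecarbaldehyde and base-triggered retro-aldol opening of the donor–acceptor cyclopropane with lactonisation give the trans formyl lactone A5. Turned down on step economy, not on risk: the sequence is stereochemically secure, but A5 carries neither the chain, nor the C3 acid, nor the methylidene. Cross-metathesis with a long-chain unsaturated ester, hydrogenation, aldehyde oxidation, carboxylation and methylenation, and ester removal would still follow, about ten steps in all. The key step would build only the ring, and the methylidene would again come last under harsh conditions.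

Key step: step 3

Assumption: whichever pseudoenantiomer of the squaramide catalyst, quinidine- or quinine-derived, delivers the (2R,3S) series is used, and the route is written for it.

## Route

Step 1
Reactants: 1 hexadecanedioic acid mono-tert-butyl ester (16-(tert-butoxy)-16-oxohexadecanoic acid)
Product: 2 tert-butyl 16-hydroxyhexadecanoate
Conditions: BH3·SMe2 (1.3 equiv), THF, 0 °C to rt; then MeOH
Reagents that add atoms: none
Why: Chemoselective borane reduction of a carboxylic acid; the acid is activated as an acyloxyborane and reduced far faster than the hindered tert-butyl ester, which should survive.

Step 2
Reactants: 2 tert-butyl 16-hydroxyhexadecanoate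
Product: 3 tert-butyl 16-oxohexadecanoate
Conditions: (2,2,6,6-tetramethylpiperidin-1-yl)oxyl (TEMPO, 10 mol%), PhI(OAc)2 (1.1 equiv), CH2Cl2, rt
Reagents that add atoms: none
Why: Oxoammonium-mediated oxidation of a primary alcohol; in the absence of water it should stop at the aldehyde, and the ester is inert. The aldehyde is used directly in step 3.

Step 3
Reactants: 3 tert-butyl 16-oxohexadecanoate; 4 itaconic anhydride (3-methylideneoxolane-2,5-dione)
Product: 6 (2R,3S)-2-[15-(tert-butoxy)-15-oxopentadecyl]-4-methylidene-5-oxooxolane-3-carboxylic acid, via aldol-adduct hydroxy anhydride 5 (not isolated)
Conditions: 3 and 4 in equimolar amounts, 4 added slowly as a solution; the N-[3,5-bis(trifluoromethyl)phenyl]squaramide of 9-amino-9-deoxy-epi-quinidine or 9-amino-9-deoxy-epi-quinine (C32H28F6N4O3, 5 mol%, pseudoenantiomer giving the (2R,3S)-lactone), tert-butyl methyl ether, −15 °C; then 1 M HCl work-up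
Reagents that add atoms: none
Why: Proposed new method: the quinuclidine nitrogen of the bifunctional catalyst should deprotonate the ring CH2 of 4 (the future C3–H, acidified by the adjacent carbonyl and the methylidene, as the easy amine-induced shift of the double bond of 4 into the ring shows), the squaramide N–H pair should hold the dienolate and the ammonium N–H should activate aldehyde 3; the closest known reaction type is the squaramide-catalysed formal cycloaddition of enolisable cyclic anhydrides (homophthalic and aryl-substituted succinic anhydrides) with aldehydes, the catalytic asymmetric form of the Fittig paraconic acid condensation, and what is new is the alkylidene-substituted, dienolisable anhydride. The dienolate should react at its alpha carbon and not at the exocyclic gamma carbon, as dienolates do in kinetically controlled aldol additions, which forms the C2–C3 bond and gives aldolate 5. The lactone ring is then closed by 5-exo-trig attack of the alkoxide oxygen on the distal, methylidene-conjugated anhydride carbonyl (the proximal carbonyl would require a four-membered ring), and collapse of the bicyclic tetrahedral intermediate opens the anhydride and releases the C3 carboxylate, so the oxolanone ring, the exocyclic alkene and the free acid all arise in one operation that keeps every atom of 3 and 4. C2 is set by the catalyst, which should direct the bound enolate to the Si face of the aldehyde; C3 is set in the same ternary complex by the enolate face, and the trans relation is reinforced because the aldol addition is reversible and the diastereomer of the aldolate that places chain and carboxyl on opposite ring faces should lactonise faster than its epimer. The step needs alpha over gamma regioselectivity, trans diastereoselectivity, enantioselectivity and survival of H3; the last is secured because 6 forms as its ammonium carboxylate, in which H3 is no longer acidic enough for the weak amine base. Slow addition of 4 to concentrated 3 is meant to let the bimolecular aldol outrun the unimolecular reprotonation of the dienolate at the exocyclic carbon.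

Step 4
Reactants: 6 (2R,3S)-2-[15-(tert-butoxy)-15-oxopentadecyl]-4-methylidene-5-oxooxolane-3-carboxylic acid
Product: 7 (2R,3S)-2-(14-carboxytetradecyl)-4-methylidene-5-oxooxolane-3-carboxylic acid
Conditions: CF3CO2H/CH2Cl2 (1:4), 0 °C to rt; evaporation, recrystallisation
Reagents that add atoms: none
Why: Acidolysis of a tert-butyl ester by an E1 pathway with loss of 2-methylpropene; alpha-methylidene lactones and their C3 acids are stable to acid, no base is present, so neither stereocentre should be touched, and crystallisation of the diacid should raise isomeric purity.

## Compound list

1 | hexadecanedioic acid mono-tert-butyl ester (16-(tert-butoxy)-16-oxohexadecanoic acid) | CC(C)(C)OC(=O)CCCCCCCCCCCCCCC(=O)O | starting material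
2 | tert-butyl 16-hydroxyhexadecanoate | CC(C)(C)OC(=O)CCCCCCCCCCCCCCCO | intermediate
3 | tert-butyl 16-oxohexadecanoate | CC(C)(C)OC(=O)CCCCCCCCCCCCCCC=O | intermediate
4 | itaconic anhydride (3-methylideneoxolane-2,5-dione) | C=C1CC(=O)OC1=O | starting material
5 | (3S)-3-[(1R)-16-(tert-butoxy)-1-hydroxy-16-oxohexadecyl]-4-methylideneoxolane-2,5-dione | C=C1C(=O)OC(=O)[C@@H]1[C@H](O)CCCCCCCCCCCCCCC(=O)OC(C)(C)C | intermediate (not isolated)
6 | (2R,3S)-2-[15-(tert-butoxy)-15-oxopentadecyl]-4-methylidene-5-oxooxolane-3-carboxylic acid | C=C1C(=O)O[C@H](CCCCCCCCCCCCCCC(=O)OC(C)(C)C)[C@H]1C(=O)O | intermediate
7 | (2R,3S)-2-(14-carboxytetradecyl)-4-methylidene-5-oxooxolane-3-carboxylic acid | C=C1C(=O)O[C@H](CCCCCCCCCCCCCCC(=O)O)[C@H]1C(=O)O | target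

## Step count and least certain steps

Total steps: 4. Longest linear sequence: 4 steps (1 → 2 → 3 → 6 → 7); 4 is a commercial reagent that enters at step 3.

**Step 3 (key step, proposed new method).** Three processes are most likely to go wrong.
- The dienolate of 4 may be reprotonated at the exocyclic carbon faster than it adds to the aldehyde. This shifts the alkene into the anhydride ring and drains the nucleophile, because an unbranched aliphatic aldehyde is a slow electrophile; with equimolar partners this shows up as incomplete conversion of 3.
- Facial discrimination may be poor for a linear aldehyde that offers the catalyst little steric differentiation.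
- The catalyst amine may add to the methylidene of 4 or of the product, and the aldehyde may self-condense.

Fallback with known chemistry, setting out from 3 and returning at 6: the boron enolate (Bu2BOTf, iPr2NEt, CH2Cl2, −78 °C) of (4S)-4-benzyl-3-(4-methoxy-4-oxobutanoyl)-1,3-oxazolidin-2-one F1, made by one N-acylation of the commercial auxiliary, is added to 3 in an Evans syn-aldol. This should give the (3S,4R) hydroxy ester imide F2. F2 lactonises onto its methyl ester (catalytic pyridinium p-toluenesulfonate, toluene, 60 °C) to the trans lactone imide F3, the syn-aldol relationship translating into the trans ring. LiOH/H2O2 (THF/H2O, 0 °C) then removes the auxiliary to give the saturated paraconic acid F4. Carboxylation at C4 with MeOMgOCO2Me (DMF, 130 °C) gives the malonic half acid F5, and aqueous formaldehyde, N-methylaniline, NaOAc and AcOH (decarboxylative Mannich methylenation) convert F5 into 6.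

**Step 4.** Acid-promoted migration of the exocyclic double bond into the ring, or re-alkylation of the acids or the alkene by the tert-butyl cation, could erode the product; poor solubility of the long-chain diacid could slow the cleavage. Fallback, setting out from 3 and returning at 7: the ester is removed before the sensitive ring exists. CF3CO2H/CH2Cl2 converts 3 into 16-oxohexadecanoic acid F6, and F6 is submitted to the conditions of step 3 with 4 to give 7 directly. This is defensible because the key step already has to tolerate one equivalent of carboxylic acid, its own product.

**Step 2.** Over-oxidation, hemiacetal ester formation between product and unreacted alcohol, and air oxidation or oligomerisation of the long-chain aldehyde during isolation could lower the quality of the aldehyde that the key step depends on. Fallback, setting out from 1 and returning at 3, which avoids the alcohol altogether: 1 is condensed with ethanethiol (EDC·HCl, catalytic DMAP, CH2Cl2) to the thioester tert-butyl 16-(ethylsulfanyl)-16-oxohexadecanoate F7, and Fukuyama reduction of F7 (Et3SiH, Pd/C, acetone, rt) gives 3 at the aldehyde oxidation level without an oxidant.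

## Further compounds

F1 | step 3 | (4S)-4-benzyl-3-(4-methoxy-4-oxobutanoyl)-1,3-oxazolidin-2-one | COC(=O)CCC(=O)N1[C@@H](Cc2ccccc2)COC1=O
F2 | step 3 | 19-tert-butyl 1-methyl (3S,4R)-3-{[(4S)-4-benzyl-2-oxo-1,3-oxazolidin-3-yl]carbonyl}-4-hydroxynonadecanedioate | COC(=O)C[C@H](C(=O)N1[C@@H](Cc2ccccc2)COC1=O)[C@H](O)CCCCCCCCCCCCCCC(=O)OC(C)(C)C
F3 | step 3 | tert-butyl 15-[(2R,3S)-3-{[(4S)-4-benzyl-2-oxo-1,3-oxazolidin-3-yl]carbonyl}-5-oxooxolan-2-yl]pentadecanoate | C1C(=O)O[C@H](CCCCCCCCCCCCCCC(=O)OC(C)(C)C)[C@H]1C(=O)N2[C@@H](Cc3ccccc3)COC2=O
F4 | step 3 | (2R,3S)-2-[15-(tert-butoxy)-15-oxopentadecyl]-5-oxooxolane-3-carboxylic acid | C1C(=O)O[C@H](CCCCCCCCCCCCCCC(=O)OC(C)(C)C)[C@H]1C(=O)O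
F5 | step 3 | (2R,3S)-2-[15-(tert-butoxy)-15-oxopentadecyl]-5-oxooxolane-3,4-dicarboxylic acid (both C4 epimers) | OC(=O)C1C(=O)O[C@H](CCCCCCCCCCCCCCC(=O)OC(C)(C)C)[C@H]1C(=O)O
F6 | step 4 | 16-oxohexadecanoic acid | OC(=O)CCCCCCCCCCCCCCC=O
F7 | step 2 | tert-butyl 16-(ethylsulfanyl)-16-oxohexadecanoate | CCSC(=O)CCCCCCCCCCCCCCC(=O)OC(C)(C)C
A1 | alternative 1 | (2R,3S)-2-(14-carboxytetradecyl)-5-oxooxolane-3-carboxylic acid | C1C(=O)O[C@H](CCCCCCCCCCCCCCC(=O)O)[C@H]1C(=O)O
A2 | alternative 2 | dimethyl (2Z)-2-(bromomethyl)but-2-enedioate (ester groups trans) | COC(=O)/C=C(\CBr)C(=O)OC
A3 | alternative 2 | methyl (2R,3S)-2-[15-(tert-butoxy)-15-oxopentadecyl]-4-methylidene-5-oxooxolane-3-carboxylate | C=C1C(=O)O[C@H](CCCCCCCCCCCCCCC(=O)OC(C)(C)C)[C@H]1C(=O)OC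
A4 | alternative 3 | 6-ethyl 3-methyl (1R,5R,6R)-2-oxabicyclo[3.1.0]hex-3-ene-3,6-dicarboxylate | CCOC(=O)[C@H]1[C@@H]2OC(C(=O)OC)=C[C@H]12
A5 | alternative 3 | (2R,3S)-5-oxo-2-(prop-2-en-1-yl)oxolane-3-carbaldehyde | C1C(=O)O[C@H](CC=C)[C@H]1C=O
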